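Flavanone numbering is used throughout (O1, C2, C3, C4, C4a, C5 to C8, C8a; ring B carries primed numbers).

## Analysis of the target

The target is a (2S)-flavanone: a chroman-4-one (aromatic ring A fused to the oxygen heterocycle ring C) that carries the aryl ring B at C2. Ring A has hydroxyls at C5 and C7 and a 3-methylbut-2-enyl (prenyl) group at C8. Ring B is a catechol (hydroxyls at C3' and C4') with a second prenyl group at C5'. C2 is the only stereocentre; it is benzylic, bonded to O1 and beta to the C4 carbonyl. It can be lost in two ways: base opens ring C to the 2'-hydroxychalcone (retro-oxa-Michael), and acid ionises the C2–O1 bond, helped by the para oxygen of ring B. The two trisubstituted alkenes rule out hydrogenolysis, ozonolysis and strong Lewis acids; each sits ortho to a phenol, so acid can close dimethylchroman rings, and the free catechol is easily oxidised. The hard points are placing the ring A prenyl group at C8 and not at C6, and setting C2 so that no later step erodes it. The strategy rests on O1 joining the stereocentre C2 to the aromatic carbon C8a: if ring C is closed by making the O1–C8a bond, C2 can be set as an ordinary secondary benzylic carbinol and its C–O bond is never formed or broken afterwards.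

## Retrosynthetic reasoning

**End game (19 back to 16).** The four phenols of 19 are unmasked last from the tetrakis(methoxymethyl) ether 18. Acetal protection is chosen because hydrogenolysis would reduce the prenyl groups, and fluoride or base at the flavanone stage would generate phenoxides that open ring C. The C4 ketone of 18 is traced to the alcohol 17 and its silyl ether 16. A C4 ketone present during ring closure would make the C2 carbinol a beta-hydroxy ketone, which under basic coupling conditions dehydrates to the chalcone or undergoes retro-aldol cleavage. Carrying C4 as a silyl ether costs a desilylation and an oxidation but removes this path.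

**Ring C (16 back to 15).** The O1–C8a bond is cut. This is the only ring bond whose formation leaves every bond at C2 untouched. The alternatives are cutting C2–O1, which means substitution at an ionisation-prone benzylic carbon, or C4–C4a, which means acid-mediated acylation. The forward reaction has to join a secondary alkoxide to a doubly ortho-substituted aryl triflate in 15 under conditions mild enough for four acetals, a silyl ether and two alkenes.

**C2 (15 back to 14).** The C2–H bond is cut, leading to the aryl ketone 14. An aryl alkyl ketone is the best substrate class for catalyst-controlled asymmetric transfer hydrogenation, so the configuration at C2 depends only on the catalyst, not on the neighbouring C4 centre.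

**Skeleton (14 back to 11 and 5).** After removal of the silyl group (13), the C3–C4 bond is cut by an aldol disconnection. This splits the molecule into two aryl halves of similar size, the methyl ketone 11 (ring B) and the aldehyde 5 (ring A), which already carries the triflate on the oxygen that becomes O1. The aldol carbinol centre need not be controlled because it is later oxidised.

**Ring A fragment (5 back to 1 and 2).** The triflate 5 comes from the phenol 4, in which the hydroxyl between the formyl and prenyl groups is the only free one. Compound 4 is traced through the triol 3 to 2,4,6-trihydroxybenzaldehyde 1 and prenyl bromide 2. C-Alkylation of the symmetric aldehyde fixes the prenyl group between two oxygens, and the later choice of which ortho oxygen becomes O1 decides that this carbon is C8.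

**Ring B fragment (11 back to 6 and 8).** The methyl ketone 11 comes from the aldehyde 9 by methyl addition and oxidation (through 10). The aryl–prenyl bond of 9 is cut to the aryl bromide 7 and the prenylstannane 8, and 7 is the bis-acetal of commercial 3-bromo-4,5-dihydroxybenzaldehyde 6. The bromide marks the prenyl position unambiguously, which no electrophilic prenylation of a catechol would do.

## Alternatives that were turned down

**Alternative 1: sigmatropic prenyl shifts on the intact flavanone.** The two aryl–prenyl bonds are disconnected to allyl aryl ethers of (2S)-naringenin A2. In the forward sense the bis-ether A3 is heated with a europium Lewis acid. Its 5-O-prenyl group should travel by a Claisen shift to C6 and a Cope shift on to C8, and its 4'-O-(1,1-dimethylallyl) group by a Claisen shift to C3', giving A1.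
- For: it is by far the shortest route. The flavanone skeleton and C2 come ready-made, no ring is built, and the Claisen–Cope sequence delivers C8 regiochemistry by itself. On step count and on avoiding a metal-catalysed ring closure it is stronger than the chosen route.
- Against: A1 has the wrong constitution for this target. Ring B of A1 has only the C4' hydroxyl, so the second catechol oxygen would still have to be introduced by ortho-hydroxylation of a phenol in the presence of two prenyl groups and an electron-rich ring A, for which no selective method is evident. Enantiopure A2 is also not dependable, since flavanones racemise through the chalcone, and prolonged heating with a Lewis acid invites the same erosion in A3 and A1.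
- Comparison: the chosen route brings both catechol oxygens in from the start and sets C2 by catalyst control.

**Alternative 2: benzannulation of ring A onto a chiral pyranone.** Ring A is dissected into four bonds (C8–C8a, C7–C8, C5–C6, C4a–C5). The forward step irradiates the diazo ketone A5 with (triisopropylsilyloxy)acetylene A6: Wolff rearrangement gives a vinylketene, cycloaddition with the ynol ether gives a cyclobutenone, and ring opening followed by six-electron electrocyclisation gives the phenol A4.
- For: the positions of the C5 hydroxyl, the C7 silyloxy group and the C8 prenyl group follow from connectivity alone, the two ring A oxygens emerge differentiated, and C2 is set early. On regiochemical certainty for ring A it is stronger than the chosen route, whose C8 placement depends on a selective protection.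
- Against: A5 is a harder target than the key precursor 15. It needs an enantiopure 2-aryl-dihydropyranone, acylation at its oxygen-bearing alkene carbon and a disubstituted diazo ketone. The photolysis has to run beside two prenyl alkenes and an enone chromophore. The carbene carries an adjacent CH2, so a 1,2-hydride shift to an enone competes with the Wolff migration. Deprotections still follow.
- Comparison: the chosen strategy asks one well-understood catalytic cycle of a substrate made from a commercial, fully oxygenated ring A.

**Alternative 3: acylative closure of ring C.** The C4–C4a bond is cut. The (3S)-3-aryl-3-aryloxypropanoic acid A8 is activated as a mixed anhydride or acid chloride and acylates the free position ortho to the ether oxygen of its phloroglucinol ring, giving the flavanone A7 directly.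
- For: C4 arrives at the ketone oxidation level. The silylation, desilylation and oxidation of the chosen route are not needed, the nucleophilic ring is very electron-rich, and six-membered acylation is classic chromanone chemistry. On redox economy it is clearly stronger.
- Against: the C2–O1 bond of A8 must first be made by substitution at a benzylic carbon whose ring has a para oxygen, so partial ionisation and loss of ee are likely. The same benzylic aryl ether then has to survive acylating acid, where it can ionise again or eliminate the phenol to a cinnamic acid. The prenyl groups and aryl silyl ethers are acid-labile too, and the final fluoride treatment of A7 generates flavanone phenoxides that can open ring C.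
- Comparison: the chosen strategy spends three extra steps and in return never exposes the C2–O bond to substitution or acid before the final deprotection.

Key step: step 11

Remarks on the chemistry:
- The aldol step creates the carbinol carbon that becomes C4 without control, and the oxidation in step 13 removes this centre again. Compounds 13 and 14 are therefore racemates, and 15, 16 and 17 are each carried as the pair of C4 epimers with uniform (S) configuration at C2; their SMILES leave the C4 centre open. The (1S,3S) epimer of 15 and the (2S,4S) epimer of 16 are one member of each pair.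
- Assumption: tributyl(3-methylbut-2-en-1-yl)stannane 8 is taken as purchasable.

## Route

**Step 1**
Reactants: 1 2,4,6-trihydroxybenzaldehyde; 2 prenyl bromide (1-bromo-3-methylbut-2-ene)
Product: 3 2,4,6-trihydroxy-3-(3-methylbut-2-en-1-yl)benzaldehyde
Conditions: DBU (1.1 equiv), THF, 0 °C to rt
Reagents that add atoms: none
Why: C-alkylation of a phloroglucinol-type phenoxide; the ring carbons C3 and C5, each flanked by two oxygens, are the most nucleophilic sites and are equivalent, so one equivalent of 2 should give the mono-C-prenyl compound, with O-prenyl and di-prenyl by-products removed by chromatography.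

**Step 2**
Reactants: 3 2,4,6-trihydroxy-3-(3-methylbut-2-en-1-yl)benzaldehyde
Product: 4 2-hydroxy-4,6-bis(methoxymethoxy)-3-(3-methylbut-2-en-1-yl)benzaldehyde
Conditions: MOMCl (2.1 equiv), i-Pr2NEt, CH2Cl2, 0 °C
Reagents that add atoms: chloromethyl methyl ether, COCCl
Why: O-alkylation with an alpha-chloro ether (acetal formation); the C4 hydroxyl (para to the formyl group) and the less hindered chelated hydroxyl at C6 should react, while the C2 hydroxyl, wedged between formyl and prenyl and hydrogen-bonded to the carbonyl, stays free.

**Step 3**
Reactants: 4 2-hydroxy-4,6-bis(methoxymethoxy)-3-(3-methylbut-2-en-1-yl)benzaldehyde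
Product: 5 2-formyl-3,5-bis(methoxymethoxy)-6-(3-methylbut-2-en-1-yl)phenyl trifluoromethanesulfonate
Conditions: Tf2O, pyridine, CH2Cl2, −20 to 0 °C
Reagents that add atoms: trifluoromethanesulfonic anhydride, O=S(=O)(OS(=O)(=O)C(F)(F)F)C(F)(F)F
Why: O-sulfonylation of the one remaining phenol; acetals, aldehyde and alkene are inert to the anhydride under pyridine buffering at this temperature.

**Step 4**
Reactants: 6 3-bromo-4,5-dihydroxybenzaldehyde
Product: 7 3-bromo-4,5-bis(methoxymethoxy)benzaldehyde
Conditions: MOMCl (2.5 equiv), i-Pr2NEt, CH2Cl2, 0 °C to rt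
Reagents that add atoms: chloromethyl methyl ether, COCCl
Why: Acetal protection of both catechol hydroxyls by O-alkylation; aldehyde and aryl bromide do not react.

**Step 5**
Reactants: 7 3-bromo-4,5-bis(methoxymethoxy)benzaldehyde; 8 tributyl(3-methylbut-2-en-1-yl)stannane
Product: 9 3,4-bis(methoxymethoxy)-5-(3-methylbut-2-en-1-yl)benzaldehyde
Conditions: Pd(PPh3)4 (5 mol%), DMF, 90 °C
Reagents that add atoms: none
Why: Stille coupling; zerovalent palladium adds to the aryl bromide, the allylstannane transmetalates, and reductive elimination from the sigma-allyl complex with palladium on the primary carbon should give the linear prenyl arene under neutral conditions that spare aldehyde and acetals.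

**Step 6**
Reactants: 9 3,4-bis(methoxymethoxy)-5-(3-methylbut-2-en-1-yl)benzaldehyde
Product: 10 (RS)-1-[3,4-bis(methoxymethoxy)-5-(3-methylbut-2-en-1-yl)phenyl]ethanol
Conditions: MeMgBr, THF, 0 °C; aq. NH4Cl
Reagents that add atoms: methylmagnesium bromide, C[Mg]Br
Why: Grignard addition to the aldehyde; the new carbinol centre is racemic and is removed in the next step.

**Step 7**
Reactants: 10 (RS)-1-[3,4-bis(methoxymethoxy)-5-(3-methylbut-2-en-1-yl)phenyl]ethanol
Product: 11 1-[3,4-bis(methoxymethoxy)-5-(3-methylbut-2-en-1-yl)phenyl]ethanone
Conditions: Dess–Martin periodinane, NaHCO3, CH2Cl2, rt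
Reagents that add atoms: none
Why: Dess–Martin oxidation of a secondary benzylic alcohol; the bicarbonate buffer protects the acetals and the alkene is not touched.

**Step 8**
Reactants: 11 1-[3,4-bis(methoxymethoxy)-5-(3-methylbut-2-en-1-yl)phenyl]ethanone; 5 2-formyl-3,5-bis(methoxymethoxy)-6-(3-methylbut-2-en-1-yl)phenyl trifluoromethanesulfonate
Product: 13 rac-2-{1-hydroxy-3-[3,4-bis(methoxymethoxy)-5-(3-methylbut-2-en-1-yl)phenyl]-3-oxopropyl}-3,5-bis(methoxymethoxy)-6-(3-methylbut-2-en-1-yl)phenyl trifluoromethanesulfonate, via ring B lithium enolate 12 (not isolated)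
Conditions: LiN(i-Pr)2, THF, −78 °C; then 5, −78 °C; AcOH, −78 °C
Reagents that add atoms: none
Why: Directed aldol addition of a preformed lithium enolate to a non-enolisable aldehyde through a closed six-membered transition state; at −78 °C addition to the formyl group should outrun attack at the triflate sulfur, and the cold acidic quench prevents retro-aldol cleavage. The carbinol centre forms as a racemate, which is harmless.

**Step 9**
Reactants: 13 racemic aldol
Product: 14 rac-2-{1-(tert-butyldimethylsilyloxy)-3-[3,4-bis(methoxymethoxy)-5-(3-methylbut-2-en-1-yl)phenyl]-3-oxopropyl}-3,5-bis(methoxymethoxy)-6-(3-methylbut-2-en-1-yl)phenyl trifluoromethanesulfonate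
Conditions: TBSOTf, 2,6-lutidine, CH2Cl2, −78 to −40 °C
Reagents that add atoms: tert-butyldimethylsilyl trifluoromethanesulfonate, CC(C)(C)[Si](C)(C)OS(=O)(=O)C(F)(F)F
Why: O-silylation of a hindered secondary alcohol with a silyl triflate and a hindered base; the low temperature and non-nucleophilic base avoid dehydration or retro-aldol of the beta-hydroxy ketone and exchange at the aryl acetals.

**Step 10**
Reactants: 14 racemic silyloxy ketone
Product: 15 2-{(3S)-1-(tert-butyldimethylsilyloxy)-3-hydroxy-3-[3,4-bis(methoxymethoxy)-5-(3-methylbut-2-en-1-yl)phenyl]propyl}-3,5-bis(methoxymethoxy)-6-(3-methylbut-2-en-1-yl)phenyl trifluoromethanesulfonate, as the pair of C1 epimers (1S,3S) and (1R,3S)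
Conditions: RuCl[(S,S)-TsDPEN](p-cymene) (2 mol%), HCO2H/Et3N (5:2), EtOAc, 40 °C
Reagents that add atoms: none
Why: Noyori asymmetric transfer hydrogenation of an aryl alkyl ketone; hydride and proton are delivered from the ruthenium hydride/amine pair in a six-membered transition state in which the aryl group sits under the cymene ligand, so the (S,S) catalyst should give the (S) carbinol at the future C2 for both enantiomers of 14. Isolated alkenes, the triflate, the silyl ether and the acetals are inert.

**Step 11**
Reactants: 15 (3S)-hydroxy triflate, both C1 epimers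
Product: 16 (2S)-4-(tert-butyldimethylsilyloxy)-5,7-bis(methoxymethoxy)-2-[3,4-bis(methoxymethoxy)-5-(3-methylbut-2-en-1-yl)phenyl]-8-(3-methylbut-2-en-1-yl)chromane, as the pair of C4 epimers (2S,4S) and (2S,4R)
Conditions: Pd(OAc)2 (5 mol%), 2-(di-tert-butylphosphino)-1,1'-binaphthyl (7 mol%), Cs2CO3, toluene, 70 °C
Reagents that add atoms: none
Why: Pd(OAc)2 is reduced in the flask to zerovalent palladium bearing one bulky phosphine, which adds oxidatively to the C8a–O bond of the triflate to give a divalent arylpalladium species. The C2 hydroxyl binds to palladium and is deprotonated by Cs2CO3, and C(aryl)–O reductive elimination from the seven-membered aryl(alkoxo)palladium chelate (Pd, C8a, C4a, C4, C3, C2, O) forms O1–C8a and returns the catalyst. The closest known reaction type is the palladium-catalysed intramolecular etherification of aryl halides and triflates with secondary alcohols to chromans (Buchwald–Hartwig C–O coupling). Ring C closes in the exo mode as a six-membered ring, the oxygen being delivered to C8a with the leaving triflate outside the new ring. No stereocentre is created; C2 keeps its (S) configuration because only its O–H bond reacts, and both C4 epimers should cyclise. The step needs reductive elimination to win over beta-hydride elimination of the benzylic alkoxide and over S–O cleavage of the triflate; the di-tert-butylphosphino group crowds palladium and accelerates reductive elimination, and the weak, barely soluble carbonate keeps free alkoxide low. The substrate helps as well: the C4 oxygen is silylated so only one alkoxide can bind, and insertion of the C8 prenyl alkene into the aryl–palladium bond would require a four-membered ring.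

**Step 12**
Reactants: 16 (2S)-4-silyloxyflavan, both C4 epimers
Product: 17 (2S)-5,7-bis(methoxymethoxy)-2-[3,4-bis(methoxymethoxy)-5-(3-methylbut-2-en-1-yl)phenyl]-8-(3-methylbut-2-en-1-yl)chroman-4-ol, as the pair of C4 epimers
Conditions: Bu4NF, THF, 0 °C to rt
Reagents that add atoms: none
Why: Fluoride-induced desilylation driven by the Si–F bond; the basic, non-acidic medium suits the ionisation-prone C4 benzylic position and leaves the acetals untouched.

**Step 13**
Reactants: 17 (2S)-flavan-4-ol, both C4 epimers
Product: 18 (2S)-5,7-bis(methoxymethoxy)-2-[3,4-bis(methoxymethoxy)-5-(3-methylbut-2-en-1-yl)phenyl]-8-(3-methylbut-2-en-1-yl)chroman-4-one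
Conditions: Dess–Martin periodinane, NaHCO3, CH2Cl2, 0 °C to rt
Reagents that add atoms: none
Why: Dess–Martin oxidation of the secondary benzylic alcohol merges both C4 epimers into one ketone; the bicarbonate buffer keeps the acid-sensitive flavan-4-ol from ionising, and C2, which is not alpha to the new carbonyl, is unaffected under these non-basic conditions.

**Step 14**
Reactants: 18 (2S)-flavanone tetrakis(methoxymethyl) ether
Product: 19 (2S)-2-[3,4-dihydroxy-5-(3-methylbut-2-en-1-yl)phenyl]-5,7-dihydroxy-8-(3-methylbut-2-en-1-yl)chroman-4-one (target)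
Conditions: HCl (ca. 1 M) in MeOH/THF, rt
Reagents that add atoms: none
Why: Acid-catalysed transacetalisation of the four aryl methoxymethyl ethers to methanol; dilute acid at room temperature should cleave the acetals faster than it adds the ortho phenols to the prenyl alkenes or ionises the C2–O1 bond.

## Compound list

1 | 2,4,6-trihydroxybenzaldehyde | O=Cc1c(O)cc(O)cc1O | starting material
2 | prenyl bromide (1-bromo-3-methylbut-2-ene) | CC(C)=CCBr | starting material
3 | 2,4,6-trihydroxy-3-(3-methylbut-2-en-1-yl)benzaldehyde | O=Cc1c(O)cc(O)c(CC=C(C)C)c1O | intermediate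
4 | 2-hydroxy-4,6-bis(methoxymethoxy)-3-(3-methylbut-2-en-1-yl)benzaldehyde | O=Cc1c(OCOC)cc(OCOC)c(CC=C(C)C)c1O | intermediate
5 | 2-formyl-3,5-bis(methoxymethoxy)-6-(3-methylbut-2-en-1-yl)phenyl trifluoromethanesulfonate | O=Cc1c(OCOC)cc(OCOC)c(CC=C(C)C)c1OS(=O)(=O)C(F)(F)F | intermediate
6 | 3-bromo-4,5-dihydroxybenzaldehyde | O=Cc1cc(O)c(O)c(Br)c1 | starting material
7 | 3-bromo-4,5-bis(methoxymethoxy)benzaldehyde | O=Cc1cc(OCOC)c(OCOC)c(Br)c1 | intermediate
8 | tributyl(3-methylbut-2-en-1-yl)stannane | CCCC[Sn](CCCC)(CCCC)CC=C(C)C | starting material
9 | 3,4-bis(methoxymethoxy)-5-(3-methylbut-2-en-1-yl)benzaldehyde | O=Cc1cc(OCOC)c(OCOC)c(CC=C(C)C)c1 | intermediate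
10 | (RS)-1-[3,4-bis(methoxymethoxy)-5-(3-methylbut-2-en-1-yl)phenyl]ethanol | CC(O)c1cc(OCOC)c(OCOC)c(CC=C(C)C)c1 | intermediate
11 | 1-[3,4-bis(methoxymethoxy)-5-(3-methylbut-2-en-1-yl)phenyl]ethanone | CC(=O)c1cc(OCOC)c(OCOC)c(CC=C(C)C)c1 | intermediate
12 | lithium enolate of 11 (lithium 1-arylethen-1-olate) | [Li]OC(=C)c1cc(OCOC)c(OCOC)c(CC=C(C)C)c1 | intermediate (not isolated)
13 | rac-2-{1-hydroxy-3-[3,4-bis(methoxymethoxy)-5-(3-methylbut-2-en-1-yl)phenyl]-3-oxopropyl}-3,5-bis(methoxymethoxy)-6-(3-methylbut-2-en-1-yl)phenyl trifluoromethanesulfonate | CC(C)=CCc1cc(C(=O)CC(O)c2c(OS(=O)(=O)C(F)(F)F)c(CC=C(C)C)c(OCOC)cc2OCOC)cc(OCOC)c1OCOC | intermediate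
14 | rac-2-{1-(tert-butyldimethylsilyloxy)-3-[3,4-bis(methoxymethoxy)-5-(3-methylbut-2-en-1-yl)phenyl]-3-oxopropyl}-3,5-bis(methoxymethoxy)-6-(3-methylbut-2-en-1-yl)phenyl trifluoromethanesulfonate | CC(C)=CCc1cc(C(=O)CC(O[Si](C)(C)C(C)(C)C)c2c(OS(=O)(=O)C(F)(F)F)c(CC=C(C)C)c(OCOC)cc2OCOC)cc(OCOC)c1OCOC | intermediate
15 | 2-{(3S)-1-(tert-butyldimethylsilyloxy)-3-hydroxy-3-[3,4-bis(methoxymethoxy)-5-(3-methylbut-2-en-1-yl)phenyl]propyl}-3,5-bis(methoxymethoxy)-6-(3-methylbut-2-en-1-yl)phenyl trifluoromethanesulfonate, C1 epimer pair (1S,3S) and (1R,3S) | CC(C)=CCc1cc([C@@H](O)CC(O[Si](C)(C)C(C)(C)C)c2c(OS(=O)(=O)C(F)(F)F)c(CC=C(C)C)c(OCOC)cc2OCOC)cc(OCOC)c1OCOC | intermediate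
16 | (2S)-4-(tert-butyldimethylsilyloxy)-5,7-bis(methoxymethoxy)-2-[3,4-bis(methoxymethoxy)-5-(3-methylbut-2-en-1-yl)phenyl]-8-(3-methylbut-2-en-1-yl)chromane, C4 epimer pair (2S,4S) and (2S,4R) | CC(C)=CCc1cc([C@@H]2CC(O[Si](C)(C)C(C)(C)C)c3c(OCOC)cc(OCOC)c(CC=C(C)C)c3O2)cc(OCOC)c1OCOC | intermediate
17 | (2S)-5,7-bis(methoxymethoxy)-2-[3,4-bis(methoxymethoxy)-5-(3-methylbut-2-en-1-yl)phenyl]-8-(3-methylbut-2-en-1-yl)chroman-4-ol, C4 epimer pair | CC(C)=CCc1cc([C@@H]2CC(O)c3c(OCOC)cc(OCOC)c(CC=C(C)C)c3O2)cc(OCOC)c1OCOC | intermediate
18 | (2S)-5,7-bis(methoxymethoxy)-2-[3,4-bis(methoxymethoxy)-5-(3-methylbut-2-en-1-yl)phenyl]-8-(3-methylbut-2-en-1-yl)chroman-4-one | CC(C)=CCc1cc([C@@H]2CC(=O)c3c(OCOC)cc(OCOC)c(CC=C(C)C)c3O2)cc(OCOC)c1OCOC | intermediate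
19 | (2S)-2-[3,4-dihydroxy-5-(3-methylbut-2-en-1-yl)phenyl]-5,7-dihydroxy-8-(3-methylbut-2-en-1-yl)chroman-4-one | CC(C)=CCc1cc([C@@H]2CC(=O)c3c(O)cc(O)c(CC=C(C)C)c3O2)cc(O)c1O | target

## Step count and least certain steps

Total step count: 14. Longest linear sequence: 11 steps (steps 4 to 7, then 8 to 14). The ring A branch (steps 1 to 3) joins at step 8.

**Step 11 (key step).**
- Risk: oxidative addition at the doubly ortho-substituted C8a triflate may be slow. That gives time for cleavage of the triflate S–O bond to the phenol, for beta-hydride elimination from the palladium alkoxide (oxidising C2 and reducing the arene), and for base-induced migration of the silyl group from the C4 oxygen to the C2 oxygen, which would remove the nucleophile.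
- Fallback: setting out from 14, the ketone is reduced with the enantiomeric catalyst RuCl[(R,R)-TsDPEN](p-cymene) in HCO2H/Et3N to the (3R) hydroxy triflate F4. The triflate is cleaved with aqueous Et4NOH in dioxane to the (3R) hydroxy phenol F5. Mitsunobu etherification (Ph3P, DIAD, THF, 0 °C) then closes ring C with inversion at the carbinol and comes back to the route at 16. This reserve gives up the main asset of the strategy, since the C2–O bond is then made by substitution and partial ionisation could lower the ee.

**Step 1 (with the regiochemistry of step 2).**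
- Risk: over-alkylation to the 3,5-diprenyl compound and competing O-prenylation may leave little of 3. The protection in step 2 may also not discriminate cleanly between the two chelated hydroxyls.
- Fallback: setting out from 1, the C4 and C6 hydroxyls are protected first (MOMCl, i-Pr2NEt) to give 2-hydroxy-4,6-bis(methoxymethoxy)benzaldehyde F1, in which the only free hydroxyl is the chelated one. It is alkylated with 3-chloro-3-methylbut-1-yne (K2CO3, KI, CuI cat., acetone, 60 °C) to the 2-methylbut-3-yn-2-yl ether F2. The alkyne is half-reduced (H2, Pd/CaCO3 poisoned with Pb(OAc)2, quinoline) to the 2-methylbut-3-en-2-yl ether F3. Heating in toluene (110 °C) then brings about an aromatic Claisen rearrangement to the only free ortho position, which delivers the normal prenyl group at C3 and comes back to the route at 4 with unambiguous regiochemistry.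

**Step 8.**
- Risk: the lithium aldolate sits next to the aryl triflate and may take over the triflyl group (O to O transfer) or revert by retro-aldol cleavage if the mixture warms. The hindered, electron-rich aldehyde may also react slowly enough for enolate attack at sulfur to compete.
- Fallback: setting out from 11, the ketone is converted (LiN(i-Pr)2, Me3SiCl, THF, −78 °C) into its trimethylsilyl enol ether F6. A Lewis-base-catalysed Mukaiyama aldol addition to 5 (LiOAc 10 mol%, DMF, −45 °C) gives the aldol trimethylsilyl ether F7, in which the alkoxide is silylated as it forms and never persists beside the triflate. Brief treatment with dilute aqueous acid in THF at 0 °C comes back to the route at 13.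

**Step 10.**
- Risk: turnover may be slow and conversion incomplete, because the ketone is attached to an electron-rich ring and carries a bulky beta substituent. Long reaction times in the formic acid medium could begin to loosen the benzylic silyl ether.
- Fallback: setting out from 14, Corey–Bakshi–Shibata reduction with (R)-2-methyl-CBS-oxazaborolidine (20 mol%) and catecholborane in toluene at −78 °C should give the same (S) carbinol and comes back to the route at 15. The aryl group acts as the large substituent, and at this temperature catecholborane does not hydroborate trisubstituted alkenes. No new compound is involved.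

**Step 14.**
- Risk: acid-catalysed addition of the C7 and C4' hydroxyls to the neighbouring prenyl alkenes (closure of dimethylchroman rings), and acid-induced ionisation at C2 with loss of ee, if acetal cleavage needs forcing.
- Fallback: setting out from 18, the aryl acetals are exchanged under non-protic conditions with Me3SiOTf and 2,2'-bipyridyl in CH2Cl2 at 0 °C to the tetrakis(trimethylsilyl) ether F8. This is hydrolysed by water at neutral pH during work-up and comes back to the route at 19.

## Further compounds

F1 | step 1 | 2-hydroxy-4,6-bis(methoxymethoxy)benzaldehyde | O=Cc1c(O)cc(OCOC)cc1OCOC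
F2 | step 1 | 4,6-bis(methoxymethoxy)-2-(2-methylbut-3-yn-2-yloxy)benzaldehyde | C#CC(C)(C)Oc1cc(OCOC)cc(OCOC)c1C=O
F3 | step 1 | 4,6-bis(methoxymethoxy)-2-(2-methylbut-3-en-2-yloxy)benzaldehyde | C=CC(C)(C)Oc1cc(OCOC)cc(OCOC)c1C=O
F4 | step 11 | 2-{(3R)-1-(tert-butyldimethylsilyloxy)-3-hydroxy-3-[3,4-bis(methoxymethoxy)-5-(3-methylbut-2-en-1-yl)phenyl]propyl}-3,5-bis(methoxymethoxy)-6-(3-methylbut-2-en-1-yl)phenyl trifluoromethanesulfonate, C1 epimer pair | CC(C)=CCc1cc([C@H](O)CC(O[Si](C)(C)C(C)(C)C)c2c(OS(=O)(=O)C(F)(F)F)c(CC=C(C)C)c(OCOC)cc2OCOC)cc(OCOC)c1OCOC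
F5 | step 11 | 2-{(3R)-1-(tert-butyldimethylsilyloxy)-3-hydroxy-3-[3,4-bis(methoxymethoxy)-5-(3-methylbut-2-en-1-yl)phenyl]propyl}-3,5-bis(methoxymethoxy)-6-(3-methylbut-2-en-1-yl)phenol, C1 epimer pair | CC(C)=CCc1cc([C@H](O)CC(O[Si](C)(C)C(C)(C)C)c2c(O)c(CC=C(C)C)c(OCOC)cc2OCOC)cc(OCOC)c1OCOC
F6 | step 8 | {1-[3,4-bis(methoxymethoxy)-5-(3-methylbut-2-en-1-yl)phenyl]ethenyloxy}trimethylsilane | C=C(O[Si](C)(C)C)c1cc(OCOC)c(OCOC)c(CC=C(C)C)c1
F7 | step 8 | rac-2-{1-(trimethylsilyloxy)-3-[3,4-bis(methoxymethoxy)-5-(3-methylbut-2-en-1-yl)phenyl]-3-oxopropyl}-3,5-bis(methoxymethoxy)-6-(3-methylbut-2-en-1-yl)phenyl trifluoromethanesulfonate | CC(C)=CCc1cc(C(=O)CC(O[Si](C)(C)C)c2c(OS(=O)(=O)C(F)(F)F)c(CC=C(C)C)c(OCOC)cc2OCOC)cc(OCOC)c1OCOC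
F0 | step 10 | none | none
F8 | step 14 | (2S)-2-[3,4-bis(trimethylsilyloxy)-5-(3-methylbut-2-en-1-yl)phenyl]-5,7-bis(trimethylsilyloxy)-8-(3-methylbut-2-en-1-yl)chroman-4-one | CC(C)=CCc1cc([C@@H]2CC(=O)c3c(O[Si](C)(C)C)cc(O[Si](C)(C)C)c(CC=C(C)C)c3O2)cc(O[Si](C)(C)C)c1O[Si](C)(C)C
A1 | alternative 1 | (2S)-7-(tert-butyldimethylsilyloxy)-5-hydroxy-2-[4-hydroxy-3-(3-methylbut-2-en-1-yl)phenyl]-8-(3-methylbut-2-en-1-yl)chroman-4-one | CC(C)=CCc1cc([C@@H]2CC(=O)c3c(O)cc(O[Si](C)(C)C(C)(C)C)c(CC=C(C)C)c3O2)ccc1O
A2 | alternative 1 | (2S)-naringenin, (2S)-5,7-dihydroxy-2-(4-hydroxyphenyl)chroman-4-one | O=C1C[C@@H](c2ccc(O)cc2)Oc2cc(O)cc(O)c12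
A3 | alternative 1 | (2S)-7-(tert-butyldimethylsilyloxy)-5-(3-methylbut-2-en-1-yloxy)-2-[4-(2-methylbut-3-en-2-yloxy)phenyl]chroman-4-one | C=CC(C)(C)Oc1ccc([C@@H]2CC(=O)c3c(OCC=C(C)C)cc(O[Si](C)(C)C(C)(C)C)cc3O2)cc1
A4 | alternative 2 | (2S)-5-hydroxy-2-[3,4-bis(methoxymethoxy)-5-(3-methylbut-2-en-1-yl)phenyl]-8-(3-methylbut-2-en-1-yl)-7-(triisopropylsilyloxy)chroman-4-one | CC(C)=CCc1cc([C@@H]2CC(=O)c3c(O)cc(O[Si](C(C)C)(C(C)C)C(C)C)c(CC=C(C)C)c3O2)cc(OCOC)c1OCOC
A5 | alternative 2 | (2S)-6-(2-diazo-5-methylhex-4-enoyl)-2-[3,4-bis(methoxymethoxy)-5-(3-methylbut-2-en-1-yl)phenyl]-2,3-dihydro-4H-pyran-4-one | CC(C)=CCC(=[N+]=[N-])C(=O)C1=CC(=O)C[C@@H](c2cc(CC=C(C)C)c(OCOC)c(OCOC)c2)O1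
A6 | alternative 2 | (triisopropylsilyloxy)acetylene | C#CO[Si](C(C)C)(C(C)C)C(C)C
A7 | alternative 3 | (2S)-5,7-bis(tert-butyldimethylsilyloxy)-2-[3,4-bis(tert-butyldimethylsilyloxy)-5-(3-methylbut-2-en-1-yl)phenyl]-8-(3-methylbut-2-en-1-yl)chroman-4-one | CC(C)=CCc1cc([C@@H]2CC(=O)c3c(O[Si](C)(C)C(C)(C)C)cc(O[Si](C)(C)C(C)(C)C)c(CC=C(C)C)c3O2)cc(O[Si](C)(C)C(C)(C)C)c1O[Si](C)(C)C(C)(C)C
A8 | alternative 3 | (3S)-3-[3,4-bis(tert-butyldimethylsilyloxy)-5-(3-methylbut-2-en-1-yl)phenyl]-3-[3,5-bis(tert-butyldimethylsilyloxy)-2-(3-methylbut-2-en-1-yl)phenoxy]propanoic acid | CC(C)=CCc1cc([C@H](CC(=O)O)Oc2cc(O[Si](C)(C)C(C)(C)C)cc(O[Si](C)(C)C(C)(C)C)c2CC=C(C)C)cc(O[Si](C)(C)C(C)(C)C)c1O[Si](C)(C)C(C)(C)C
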